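**Plan**

- Retrosynthesis first cuts the two aryl–C(=O) bonds to the resorcinol rings (both ketones from one diacid derivative and one aryl-metal). It then cuts the C3–C3a bond of the dihydrobenzofuran, and last the C2–aryl bond of a flavanone.
- Enabling feature: C3 of the 2,3-dihydrobenzofuran carries both the fused-arene carbon C3a and an exocyclic acyl carbon, next to the O1–C2(aryl) unit. This is the pattern left when the C4a–C4 bond of a 2-arylchroman-4-one moves to C3 and C4 is pushed out as a carboxyl carbon, so O1, C2 and the benzo ring map onto a flavanone.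
- Forward order: the phenol ring is acetylated (Fries), the pyranone ring is closed (chromone), the C2 aryl group is added, the six-membered ring is contracted to the dihydrofuran, and the two esters are turned into the two aryl ketones.
- Stereochemistry: the target SMILES encodes the 2,3-trans (2S,3S) isomer. C2 comes from a catalyst-controlled Rh conjugate addition; C3 is set by C2 during the ring contraction and remains the thermodynamically preferred trans epimer afterwards.

Key step: step 5

**Step 1**
Reactants: 1 methyl 3-(4-hydroxyphenyl)propanoate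
Product: 3 methyl 3-(3-acetyl-4-hydroxyphenyl)propanoate, via aryl acetate 2 (not isolated)
Conditions: AcCl, PhCl, 80 °C; then AlCl3 (3 equiv), 120 °C; ice/aq. HCl
Reagents that add atoms: acetyl chloride, CC(Cl)=O
Why: One-pot O-acetylation and Fries rearrangement, in which the blocked para position sends the acyl group ortho to the phenol oxygen and an aliphatic methyl ester is expected to survive as it does in the Fries rearrangement of methyl 4-acetoxybenzoate.

**Step 2**
Reactants: 3 methyl 3-(3-acetyl-4-hydroxyphenyl)propanoate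
Product: 5 methyl 3-(4-oxo-4H-chromen-6-yl)propanoate, via enaminone 4 (not isolated)
Conditions: Me2NCH(OMe)2, toluene, 100 °C; evaporate; conc. HCl, CH2Cl2, 40 °C
Reagents that add atoms: N,N-dimethylformamide dimethyl acetal, COC(OC)N(C)C
Why: Enaminone condensation of the methyl ketone followed by acid-promoted addition–elimination of the phenol (loss of dimethylamine) is the standard chromone synthesis and leaves the remote ester alone.

**Step 3**
Reactants: 6 4-hydroxyphenylboronic acid
Product: 7 4-(methanesulfonyloxy)phenylboronic acid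
Conditions: MsCl, pyridine, THF, 0 °C → rt; 1 M HCl work-up
Reagents that add atoms: methanesulfonyl chloride, CS(Cl)(=O)=O
Why: O-Sulfonylation of the phenol, with any B–O sulfonate or boroxine hydrolysed back to the boronic acid in the acidic aqueous work-up.

**Step 4**
Reactants: 5 methyl 3-(4-oxo-4H-chromen-6-yl)propanoate; 7 4-(methanesulfonyloxy)phenylboronic acid
Product: 8 methyl 3-[(2S)-2-[4-(methanesulfonyloxy)phenyl]-4-oxo-3,4-dihydro-2H-chromen-6-yl]propanoate
Conditions: 7 (2 equiv), [Rh(OH)(cod)]2 (cat.), (S)-MeO-F12-BIPHEP (cat.), CH2Cl2/H2O, 20 °C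
Reagents that add atoms: none
Why: Hayashi–Miyaura rhodium-catalysed asymmetric 1,4-addition of an arylboronic acid to a chromone, in which the aryl–Rh(I) complex of the electron-poor biaryl bisphosphine carbometalates one face of C2=C3 and sets C2 (S is predicted for the S ligand by the usual quadrant model and is to be confirmed by CD on the first batch), at a temperature and pH where the flavanone does not ring-open.

**Step 5**
Reactants: 8 methyl 3-[(2S)-2-[4-(methanesulfonyloxy)phenyl]-4-oxo-3,4-dihydro-2H-chromen-6-yl]propanoate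
Product: 11 methyl (2S,3S)-2-[4-(methanesulfonyloxy)phenyl]-5-(3-methoxy-3-oxopropyl)-2,3-dihydro-1-benzofuran-3-carboxylate (2,3-trans), via enol ether 9 (not isolated), via iodane ketal 10 (not isolated)
Conditions: PhI(OAc)2 (1.2 equiv), HC(OMe)3, cat. conc. H2SO4, rt; aq. NaHCO3
Reagents that add atoms: trimethyl orthoformate, COC(OC)OC
Why: Acidic orthoformate converts the ketone of 8 into enol ether 9, which the iodine(III) reagent attacks at C3 on the face anti to the C2 aryl group, and methanol capture of the oxocarbenium ion gives the trans 3-iodanyl 4,4-dimethyl ketal 10. With the C3–I bond antiperiplanar to C4–C4a, the ketal oxygens push the aryl carbon C4a from C4 to C3 as iodobenzene leaves, and the dimethoxycarbenium ion at the extruded C4 collapses to the methyl ester; this is the known iodine(III) (or thallium(III)) oxidative ring contraction of flavanones, a semipinacol-type 1,2-aryl shift. The dihydrofuran ring is therefore not closed by a cyclisation but arises by contraction of the pyranone through the single shift that makes the C3–C3a bond. The new C3 stereocentre is under substrate control by C2: anti addition of the iodane followed by invertive migration places the ester trans to the aryl group, which is also the thermodynamic arrangement, so C3 becomes S while C2 (S) is not touched. The selectivity needed is migration of C4a in preference to 2-aryl migration (isoflavone), methanol substitution at C3 or elimination to the flavone. It is secured by the ketal push, by the migrating carbon being ortho to the O1-bearing carbon and hence electron-rich, and by the electron-poor mesyloxyphenyl group, which also keeps the benzylic C2–O1 bond from ionising in acid.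

**Step 6**
Reactants: 11 methyl (2S,3S)-2-[4-(methanesulfonyloxy)phenyl]-5-(3-methoxy-3-oxopropyl)-2,3-dihydro-1-benzofuran-3-carboxylate
Product: 12 (2S,3S)-5-(2-carboxyethyl)-2-(4-hydroxyphenyl)-2,3-dihydro-1-benzofuran-3-carboxylic acid
Conditions: 2 M NaOH (excess), MeOH/THF, 55 °C, Ar; then 1 M HCl, 0 °C
Reagents that add atoms: sodium hydroxide, [Na+].[OH-]
Why: Saponification of both methyl esters and hydroxide cleavage of the aryl methanesulfonate in one operation, at a stage where C3 is a non-enolisable carboxylate and ring opening from C3 would be the reverse of a disfavoured 5-endo-trig closure, so the trans (2S,3S) array should persist.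

**Step 7**
Reactants: 12 (2S,3S)-5-(2-carboxyethyl)-2-(4-hydroxyphenyl)-2,3-dihydro-1-benzofuran-3-carboxylic acid
Product: 13 (2S,3S)-2-(4-hydroxyphenyl)-N-methoxy-5-{3-[methoxy(methyl)amino]-3-oxopropyl}-N-methyl-2,3-dihydro-1-benzofuran-3-carboxamide
Conditions: MeNH(OMe)·HCl, EDC·HCl, HOBt, N-methylmorpholine, DMF, 0 °C → rt
Reagents that add atoms: N,O-dimethylhydroxylamine hydrochloride, CNOC.Cl
Why: Carbodiimide/HOBt amide coupling to the bis-Weinreb amide, in which the active esters acylate the hydroxylamine far faster than the free phenol and C3 can only drift towards the favoured trans epimer.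

**Step 8**
Reactants: 14 4-bromobenzene-1,3-diol
Product: 15 2,4-bis(benzyloxy)-1-bromobenzene
Conditions: BnBr (2.2 equiv), K2CO3, DMF, 60 °C
Reagents that add atoms: benzyl bromide, BrCc1ccccc1
Why: Williamson O-benzylation of both phenols under carbonate conditions.

**Step 9**
Reactants: 13 (2S,3S)-2-(4-hydroxyphenyl)-N-methoxy-5-{3-[methoxy(methyl)amino]-3-oxopropyl}-N-methyl-2,3-dihydro-1-benzofuran-3-carboxamide; 15 2,4-bis(benzyloxy)-1-bromobenzene
Product: 17 1-[2,4-bis(benzyloxy)phenyl]-3-[(2S,3S)-3-[2,4-bis(benzyloxy)benzoyl]-2-(4-hydroxyphenyl)-2,3-dihydro-1-benzofuran-5-yl]propan-1-one, via aryllithium 16 (not isolated)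
Conditions: 15 (4.2 equiv), n-BuLi (4.0 equiv), THF, −78 °C; then 13 in THF, −78 → −30 °C; aq. NH4Cl
Reagents that add atoms: none
Why: Bromine–lithium exchange followed by a double Weinreb ketone synthesis, in which one equivalent of 16 deprotonates the phenol and two add to the amides to give chelated tetrahedral adducts that release the ketones only on quench, so over-addition is excluded and C3 stays in the thermodynamic trans arrangement.

**Step 10**
Reactants: 17 1-[2,4-bis(benzyloxy)phenyl]-3-[(2S,3S)-3-[2,4-bis(benzyloxy)benzoyl]-2-(4-hydroxyphenyl)-2,3-dihydro-1-benzofuran-5-yl]propan-1-one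
Product: 18 1-(2,4-dihydroxyphenyl)-3-[(2S,3S)-3-(2,4-dihydroxybenzoyl)-2-(4-hydroxyphenyl)-2,3-dihydro-1-benzofuran-5-yl]propan-1-one
Conditions: H2 (1 atm), 10% Pd/C, EtOAc/MeOH, rt
Reagents that add atoms: none
Why: Catalytic hydrogenolysis of the four aryl benzyl ethers under neutral conditions, which should be cleaved faster than the cyclic secondary benzylic C2–O1 bond and should leave the hydrogen-bonded 2-hydroxyaryl ketones unreduced.

**Compound list**

1 | methyl 3-(4-hydroxyphenyl)propanoate | COC(=O)CCc1ccc(O)cc1 | starting material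
2 | methyl 3-(4-acetoxyphenyl)propanoate (formed in situ) | COC(=O)CCc1ccc(OC(C)=O)cc1 | intermediate
3 | methyl 3-(3-acetyl-4-hydroxyphenyl)propanoate | COC(=O)CCc1ccc(O)c(C(C)=O)c1 | intermediate
4 | methyl 3-{3-[(2E)-3-(dimethylamino)prop-2-enoyl]-4-hydroxyphenyl}propanoate (formed in situ) | COC(=O)CCc1ccc(O)c(C(=O)/C=C/N(C)C)c1 | intermediate
5 | methyl 3-(4-oxo-4H-chromen-6-yl)propanoate | COC(=O)CCc1ccc2occc(=O)c2c1 | intermediate
6 | 4-hydroxyphenylboronic acid | OB(O)c1ccc(O)cc1 | starting material
7 | 4-(methanesulfonyloxy)phenylboronic acid | CS(=O)(=O)Oc1ccc(cc1)B(O)O | intermediate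
8 | methyl 3-[(2S)-2-[4-(methanesulfonyloxy)phenyl]-4-oxo-3,4-dihydro-2H-chromen-6-yl]propanoate | O=C1C[C@@H](c2ccc(OS(C)(=O)=O)cc2)Oc2ccc(CCC(=O)OC)cc12 | intermediate
9 | methyl 3-[(2S)-4-methoxy-2-[4-(methanesulfonyloxy)phenyl]-2H-chromen-6-yl]propanoate (enol ether, formed in situ) | COC1=C[C@@H](c2ccc(OS(C)(=O)=O)cc2)Oc2ccc(CCC(=O)OC)cc12 | intermediate
10 | methyl 3-[2,3-trans-3-[acetoxy(phenyl)-λ3-iodanyl]-4,4-dimethoxy-2-[4-(methanesulfonyloxy)phenyl]-3,4-dihydro-2H-chromen-6-yl]propanoate (C2 as in 8; formed in situ) | COC1(OC)[C@H](I(OC(C)=O)c3ccccc3)[C@@H](c2ccc(OS(C)(=O)=O)cc2)Oc2ccc(CCC(=O)OC)cc12 | intermediate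
11 | methyl (2S,3S)-2-[4-(methanesulfonyloxy)phenyl]-5-(3-methoxy-3-oxopropyl)-2,3-dihydro-1-benzofuran-3-carboxylate | COC(=O)CCc1ccc2c(c1)[C@H](C(=O)OC)[C@@H](c1ccc(OS(C)(=O)=O)cc1)O2 | intermediate
12 | (2S,3S)-5-(2-carboxyethyl)-2-(4-hydroxyphenyl)-2,3-dihydro-1-benzofuran-3-carboxylic acid | OC(=O)CCc1ccc2c(c1)[C@H](C(O)=O)[C@@H](c1ccc(O)cc1)O2 | intermediate
13 | (2S,3S)-2-(4-hydroxyphenyl)-N-methoxy-5-{3-[methoxy(methyl)amino]-3-oxopropyl}-N-methyl-2,3-dihydro-1-benzofuran-3-carboxamide | CON(C)C(=O)CCc1ccc2c(c1)[C@H](C(=O)N(C)OC)[C@@H](c1ccc(O)cc1)O2 | intermediate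
14 | 4-bromobenzene-1,3-diol (4-bromoresorcinol) | Oc1ccc(Br)c(O)c1 | starting material
15 | 2,4-bis(benzyloxy)-1-bromobenzene | Brc1ccc(OCc2ccccc2)cc1OCc1ccccc1 | intermediate
16 | [2,4-bis(benzyloxy)phenyl]lithium (formed in situ) | [Li]c1ccc(OCc2ccccc2)cc1OCc1ccccc1 | intermediate
17 | 1-[2,4-bis(benzyloxy)phenyl]-3-[(2S,3S)-3-[2,4-bis(benzyloxy)benzoyl]-2-(4-hydroxyphenyl)-2,3-dihydro-1-benzofuran-5-yl]propan-1-one | O=C(CCc1ccc2c(c1)[C@H](C(=O)c1ccc(OCc3ccccc3)cc1OCc1ccccc1)[C@@H](c1ccc(O)cc1)O2)c1ccc(OCc2ccccc2)cc1OCc1ccccc1 | intermediate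
18 | 1-(2,4-dihydroxyphenyl)-3-[(2S,3S)-3-(2,4-dihydroxybenzoyl)-2-(4-hydroxyphenyl)-2,3-dihydro-1-benzofuran-5-yl]propan-1-one | O=C(CCc1ccc2c(c1)[C@H](C(=O)c1ccc(O)cc1O)[C@@H](c1ccc(O)cc1)O2)c1ccc(O)cc1O | target

**Count**

Total steps: 10. Longest linear sequence: 8 steps (1, 2, 4, 5, 6, 7, 9, 10, from compound 1). Steps 3 and 8 are one-step side branches.

**Steps most likely to fail**

Step 5. Methanol may displace the C3 iodane, or C2–H may be lost to give the flavone, before the aryl carbon migrates. The acidic medium may also open the pyranone reversibly and erode the C2 configuration. The fallback is a different ring contraction that forms the same C3–C3a bond. Setting out from 8, lithium hexamethyldisilazide at −78 °C and 2,2,2-trifluoroethyl trifluoroacetate should give the 3-trifluoroacetyl flavanone F1. With methanesulfonyl azide and triethylamine in wet acetonitrile, F1 should undergo detrifluoroacetylative diazo transfer to the 3-diazoflavanone F2. Irradiation in methanol should then trigger a Wolff rearrangement in which C4a again shifts from C4 to C3 and methanol adds to the ketene. This should give the ring-contracted diester as a mixture of 11 and its cis epimer F3. Catalytic DBU should equilibrate the cis epimer F3 to the trans ester, so the route is rejoined at 11.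

Step 9. The aryllithium may deprotonate C3 of the hindered α-aryl Weinreb amide, or induce loss of formaldehyde from the N-methoxy group, faster than it adds, so that only the side-chain ketone forms. The fallback goes through the lower oxidation level. Setting out from 13, LiAlH4 in THF at −40 °C should reduce both amides to the dialdehyde F4. The organocerium reagent made from 16 and anhydrous CeCl3 should add to both formyl groups at −78 °C without enolisation and give the bis-carbinol F5 (a mixture of carbinol epimers). Activated MnO2 in CH2Cl2 should then oxidise both electron-rich benzylic carbinols in the presence of the free phenol, and the route is rejoined at 17.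

Step 4. Protodeboronation of the electron-poor boronic acid may outrun carbometalation of the sluggish vinylogous ester, or facial discrimination may prove insufficient. The fallback builds the pyranone by oxa-Michael closure and resolves it. Setting out from 3, commercial 4-hydroxybenzaldehyde is mesylated (MsCl, Et3N) to 4-formylphenyl methanesulfonate F6. Acid-mediated Claisen–Schmidt condensation with 3 (HCl generated from SOCl2 in MeOH, which spares ester and sulfonate) should give the 2'-hydroxychalcone F7. Sodium acetate in refluxing methanol should close it to the racemic flavanone F8. Kinetic resolution by Noyori transfer hydrogenation (the Ru–TsDPEN antipode that consumes the R ketone, HCO2H/Et3N) should reduce the unwanted enantiomer to the cis-flavan-4-ol F9. The S ketone that remains is separated by chromatography and rejoins the route at 8.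

**Further compounds**

F1 | step 5 | methyl 3-[(2S)-2-[4-(methanesulfonyloxy)phenyl]-4-oxo-3-(trifluoroacetyl)-3,4-dihydro-2H-chromen-6-yl]propanoate (C3 epimers/enol) | O=C1C(C(=O)C(F)(F)F)[C@@H](c2ccc(OS(C)(=O)=O)cc2)Oc2ccc(CCC(=O)OC)cc12
F2 | step 5 | methyl 3-[(2R)-3-diazo-2-[4-(methanesulfonyloxy)phenyl]-4-oxo-3,4-dihydro-2H-chromen-6-yl]propanoate (C2 spatially as in 8; descriptor changes by CIP priority only) | O=C1C(=[N+]=[N-])[C@@H](c2ccc(OS(C)(=O)=O)cc2)Oc2ccc(CCC(=O)OC)cc12
F3 | step 5 | methyl (2S,3R)-2-[4-(methanesulfonyloxy)phenyl]-5-(3-methoxy-3-oxopropyl)-2,3-dihydro-1-benzofuran-3-carboxylate (2,3-cis) | COC(=O)CCc1ccc2c(c1)[C@@H](C(=O)OC)[C@@H](c1ccc(OS(C)(=O)=O)cc1)O2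
F4 | step 9 | (2S,3S)-2-(4-hydroxyphenyl)-5-(3-oxopropyl)-2,3-dihydro-1-benzofuran-3-carbaldehyde | O=CCCc1ccc2c(c1)[C@H](C=O)[C@@H](c1ccc(O)cc1)O2
F5 | step 9 | 1-[2,4-bis(benzyloxy)phenyl]-3-[2,3-trans-3-{[2,4-bis(benzyloxy)phenyl](hydroxy)methyl}-2-(4-hydroxyphenyl)-2,3-dihydro-1-benzofuran-5-yl]propan-1-ol (ring centres as in 13; carbinol epimers) | OC(CCc1ccc2c(c1)[C@H](C(O)c1ccc(OCc3ccccc3)cc1OCc1ccccc1)[C@@H](c1ccc(O)cc1)O2)c1ccc(OCc2ccccc2)cc1OCc1ccccc1
F6 | step 4 | 4-formylphenyl methanesulfonate | CS(=O)(=O)Oc1ccc(C=O)cc1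
F7 | step 4 | methyl 3-{4-hydroxy-3-[(2E)-3-[4-(methanesulfonyloxy)phenyl]prop-2-enoyl]phenyl}propanoate | COC(=O)CCc1ccc(O)c(C(=O)/C=C/c2ccc(OS(C)(=O)=O)cc2)c1
F8 | step 4 | methyl 3-[2-[4-(methanesulfonyloxy)phenyl]-4-oxo-3,4-dihydro-2H-chromen-6-yl]propanoate (racemic) | O=C1CC(c2ccc(OS(C)(=O)=O)cc2)Oc2ccc(CCC(=O)OC)cc12
F9 | step 4 | methyl 3-[(2R,4R)-4-hydroxy-2-[4-(methanesulfonyloxy)phenyl]-3,4-dihydro-2H-chromen-6-yl]propanoate (2,4-cis) | O[C@@H]1C[C@H](c2ccc(OS(C)(=O)=O)cc2)Oc2ccc(CCC(=O)OC)cc12
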